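Compound numbers 1–35 are fixed by the steps below and are used throughout. Carbons carry labdane numbers (ring A: C1–C5 and C10; ring B: C5–C10; C11–C16 chain on C9; C17 on C8; methyl C18 and carboxyl C19 on C4; methyl C20 on C10), and β is the face of C20. TBS = tert-butyldimethylsilyl; "RB" = the ring B unit (6R,8S)-6-[2-(TBS-oxy)ethyl]-7-methylidene-1,4-dioxaspiro[4.5]decan-8-yl.

## Analysis of the target

The target is a labdane-type diacid on a cis-fused decalin, with an exocyclic C8=C17 methylene and, on C9, a chain ending in an (E)-3-methylbut-2-enoic acid. It has five stereocentres, (2S,4R,5S,9S,10R). The C20 methyl, H5, the C18 methyl, the C2 hydroxyl and the C9 chain lie on the β face; the C19 carboxyl and H9 lie on the α face. C4 and C10 are quaternary and flank C5, so three contiguous, crowded carbons define the ring fusion. Sensitive points are the 1,1-disubstituted alkene (acid moves it into the ring), the geometry of the enoic acid, C9 once C8 is a ketone, and the C19 carboxyl, whose esters resist hydrolysis. The hard parts are setting C4, C5 and C10 on a mobile cis-decalin, and setting C2, whose outcome under a given reduction depends on which chair ring A adopts. The plan rests on one relationship: C10 bears a methyl cis to H5 and lies β to the oxygenated C2. C20 can therefore begin as an exocyclic methylene on ring B and be captured, with C10, by a C1 carbenoid tethered to C5 through C2–C3–C4; cleaving the cyclopropane then leaves the angular methyl and the C2 carbonyl.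

## Retrosynthetic reasoning

**35 from 34 from 33.** The carboxyls are freed last. The side-chain ester and the C2 acetate fall to hydroxide. The C19 ester sits on quaternary C4, so it is cut at the methyl–oxygen bond instead, which avoids the shielded acyl carbon.

**33 from 29 and 31 (C12–C13).** This cut splits off a four-carbon unit whose alkene geometry is fixed beforehand in enol triflate 31 (from 30). It leaves only a two-carbon arm on C9. The forward step must join the sp3 zinc reagent 32 to the sp2 triflate with retention.

**29 back to 25 (via 28, 27, 26).** These are functional-group changes. The C8 methylene comes from ketone 26 by a non-basic methylenation, since C9 is enolisable. The ketal is kept until all reductions are over.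

**25 from 24 from 23 (C2–H).** The carbinol is made from the C2 ketone by kinetic hydride delivery. In the labdane-like chair of ring A the two axial β methyls flank C2, so hydride comes from the α face. Equilibrating reduction in the same pot as the ring opening would favour the equatorial alcohol of that chair, which is the wrong (2α) epimer. The ketone is therefore isolated first.

**23 from 21 (C1–C20).** Electron transfer to the cyclopropyl ketone breaks the external cyclopropane bond and unveils the C10 methyl.

**21 from 20 (C1–C10 and C1–C20).** This is the key disconnection. Both bonds to C1 are cut, giving diazoketone 20, in which C20 is an exocyclic methylene. The forward step must add the carbenoid to the alkene face on the side of C4.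

**20 back to 14 (via 18, 17, 16).** C1 is a one-carbon diazo unit added to the C2 acid. The two carboxyls of diacid 16 differ only in hindrance, which is enough: both are methylated, then only the unhindered ester is hydrolysed. Both carboxyl carbons, C3, C4 and C18 come from lactone 14.

**14 from 9 and 12 (C4–C5).** A Claisen rearrangement forms the bond between quaternary C4 and C5 and moves the ring alkene out to C10=C20. An open-chain ester enolate with methyl and CH2CH2OR on the α carbon has no reliable geometry. The ketene acetal is therefore taken from the ortho ester of a lactone (12, from 10), where the ring fixes it (13). The existing C9 centre directs the new bond to the opposite face.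

**9 back to 3 (via 7, 6, 5).** C20 is added to the vinyl iodide as a one-carbon electrophile. The C9–C11 bond comes from an earlier orthoester Claisen rearrangement of allylic alcohol 3, which transfers the carbinol configuration to C9 and places the alkene at C5=C10.

**3 from 2 from 1.** An oxazaborolidine-catalysed reduction of iodo-enone 2 is the only source of absolute configuration. The iodine, put on enone 1 first, serves both the reduction and the later C20 installation.

## Alternatives that were turned down

**Alternative 1:** Masked o-quinone adduct, then anionic oxy-Cope.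
- Disconnection: the C4–C5 bond, made by a [3,3] shift that also breaks a C2–C7 bond of a bridged carbinol derived from a Diels–Alder reaction of a dienone dimethyl ketal.
- Forward key step: rearrangement of the C2 potassium alkoxide gives, after protonation, A1. A1 is a cis-decalin C2 ketone with a C6=C7 alkene, a C1 dimethyl ketal, the C8 oxygen tied to C12 as a tetrahydrofuran, and C19 as a silyl ether.
- For: the shift runs through a boat fixed by the bicyclic frame, so the cis fusion and the C4/C5/C10 relationship are transferred with high fidelity. This is arguably more secure than carbenoid face selection.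
- Against: A1 is functionalised in the wrong places. C1 must be deoxygenated beside the C2 ketone, C6=C7 saturated, C19 raised two oxidation levels, and the C8–O–C12 ether opened and turned into a C8 methylene. The C2 carbinol problem is unchanged.
- Comparison: stronger on ring-fusion reliability. The chosen route offers a key-step product (21) in which every carbon is at, or one step from, its final oxidation level.

**Alternative 2:** Vinyl radical closure of ring B.
- Disconnection: the C8–C9 bond.
- Forward key step: a tin hydride generates a C8 vinyl radical from a 2-bromoalkene, which adds 6-exo to C9 of an unsaturated ester on C10. This gives A2, a cis-decalin with the C8 methylene, a C2 silyl ether, the C19 ester and a C11–C12 ester.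
- For: A2 already has the exocyclic methylene and the protected 2β oxygen. There is no ketal, no methylenation and no late carbinol problem. After the key step it is clearly shorter than the chosen route.
- Against: C9 is created next to quaternary C10 with control only from a flexible chain on a monocyclic ring A, and both epimers are plausible. The vinyl radical can also abstract hydrogen from C1 or C20. The substrate must already hold C2, C4, C5 and C10 on one cyclohexane, and the disconnection gives no way to make them. Stoichiometric tin is needed.
- Comparison: better step count after the key step and a secure C2. The chosen route gives a defined way to build C4 (ring-locked Claisen) and C10 (tethered carbenoid), and makes C9 first, where it is easiest to control.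

**Alternative 3:** Intramolecular Diels–Alder reaction.
- Disconnection: C3–C4 and C5–C10 together, closing rings A and B at once from an open-chain triene. The diene is a 2-silyloxy diene (C3=C2–C1=C10), the dienophile a (Z)-2-methyl enoate (C4=C5), linked through C6–C9.
- Forward key step: heating gives A3, which is the C2 silyl enol ether of ketone 23.
- For: the most convergent plan. Three stereocentres and both rings form in one step, and hydrolysis of A3 lands exactly on 23. On step economy it is stronger than the chosen route.
- Against: the cycloaddition must join a fully substituted diene terminus (C10) to a trisubstituted dienophile carbon (C4). The diene carries its tether cis, which disfavours the s-cis conformer, so high temperature is needed and 1,5-hydrogen shifts compete. Cis versus trans fusion depends on a small endo/exo preference, and facial control rests on C9 alone.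
- Comparison: shorter if it worked. The chosen route sets the same three centres in three separate, substrate-constrained events and accepts more steps for that.

Key step: step 13

Assumption: lactone 10 is used as the racemate, because its stereocentre becomes sp2 in ketene acetal 13.

## Route

Step 1
Reactants: 1 1,4-dioxaspiro[4.5]dec-6-en-8-one
Product: 2 7-iodo-1,4-dioxaspiro[4.5]dec-6-en-8-one
Conditions: I2, pyridine, CH2Cl2, 0 °C → rt
Reagents that add atoms: iodine, II
Why: α-Iodination of an enone by conjugate addition of pyridine, iodination of the enolate and elimination (Johnson α-iodination); the iodine enlarges one carbonyl flank for step 2 and is the handle for C20 in step 6.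

Step 2
Reactants: 2 7-iodo-1,4-dioxaspiro[4.5]dec-6-en-8-one
Product: 3 (8R)-7-iodo-1,4-dioxaspiro[4.5]dec-6-en-8-ol
Conditions: (S)-2-methyl-CBS-oxazaborolidine (15 mol %), BH3·SMe2, THF, −20 °C
Reagents that add atoms: none
Why: Corey–Bakshi–Shibata reduction; the iodoalkenyl flank acts as the large group, so the (S)-catalyst should give the (8R) carbinol (C5), the only source of absolute configuration in the route.

Step 3
Reactants: 3 (8R)-7-iodo-1,4-dioxaspiro[4.5]dec-6-en-8-ol
Product: 5 ethyl [(6S)-7-iodo-1,4-dioxaspiro[4.5]dec-7-en-6-yl]acetate, via ketene acetal 4 (not isolated)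
Conditions: MeC(OEt)3, EtCO2H (cat.), xylene, 140 °C, EtOH distilled off
Reagents that add atoms: triethyl orthoacetate, CC(OCC)(OCC)OCC
Why: Johnson orthoester Claisen rearrangement; the [3,3] shift is suprafacial across the ring, so the CH2CO2Et group reaches C9 on the face the C5–O bond leaves, which relays the carbinol configuration to C9 and moves the alkene to C5=C10.

Step 4
Reactants: 5 ethyl [(6S)-7-iodo-1,4-dioxaspiro[4.5]dec-7-en-6-yl]acetate
Product: 6 2-[(6S)-7-iodo-1,4-dioxaspiro[4.5]dec-7-en-6-yl]ethanol
Conditions: i-Bu2AlH, CH2Cl2, −78 → 0 °C; aq. potassium sodium tartrate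
Reagents that add atoms: none
Why: Hydride reduction of the ester to the C12 alcohol; the vinyl iodide and ketal are inert to i-Bu2AlH at low temperature.

Step 5
Reactants: 6 2-[(6S)-7-iodo-1,4-dioxaspiro[4.5]dec-7-en-6-yl]ethanol
Product: 7 tert-butyl{2-[(6S)-7-iodo-1,4-dioxaspiro[4.5]dec-7-en-6-yl]ethoxy}dimethylsilane
Conditions: TBSCl, imidazole, DMF, rt
Reagents that add atoms: tert-butyl(chloro)dimethylsilane, CC(C)(C)[Si](C)(C)Cl
Why: Silylation of a primary alcohol; the ether should survive every step up to step 19, including lithium in ammonia.

Step 6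
Reactants: 7 tert-butyl{2-[(6S)-7-iodo-1,4-dioxaspiro[4.5]dec-7-en-6-yl]ethoxy}dimethylsilane
Product: 9 [(6R)-6-[2-(TBS-oxy)ethyl]-1,4-dioxaspiro[4.5]dec-7-en-7-yl]methanol, via vinyllithium 8 (not isolated)
Conditions: t-BuLi (2.1 equiv), Et2O, −78 °C; (CH2O)n, −78 °C → rt
Reagents that add atoms: formaldehyde (as paraformaldehyde), C=O
Why: Iodine–lithium exchange and addition of the vinyllithium to formaldehyde install C20 as a hydroxymethyl group; 8 has no β leaving group and is stable at −78 °C.

Step 7
Reactants: 10 3-methyloxolan-2-one (α-methyl-γ-butyrolactone)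
Product: 12 2,2-diethoxy-3-methyloxolane, via lactonium tetrafluoroborate 11 (not isolated)
Conditions: Et3OBF4, CH2Cl2, rt; then NaOEt, EtOH, −10 °C
Reagents that add atoms: triethyloxonium tetrafluoroborate, CC[O+](CC)CC.F[B-](F)(F)F; sodium ethoxide, CC[O-].[Na+]
Why: O-Ethylation of the lactone carbonyl (Meerwein alkylation) and capture of the cation by ethoxide give the cyclic ortho ester.

Step 8
Reactants: 9 [(6R)-6-[2-(TBS-oxy)ethyl]-1,4-dioxaspiro[4.5]dec-7-en-7-yl]methanol; 12 2,2-diethoxy-3-methyloxolane
Product: 14 (3R)-3-methyl-3-RB-oxolan-2-one (C19-to-C2 lactone), via cyclic ketene acetal 13 (not isolated)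
Conditions: 12 (3 equiv), t-BuCO2H (10 mol %), xylene, 140 °C, EtOH distilled off
Reagents that add atoms: none
Why: Ortho-lactone variant of the Johnson–Claisen rearrangement; exchange and loss of ethanol give 13, whose geometry is fixed by the ring (methyl cis to the allylic oxygen), so a chair transition state puts the methyl axial and should set C4 as (R). The C4–C5 bond should form on the ring B face opposite the C9 arm, setting C5 as (S), and the alkene moves to C10=C20.

Step 9
Reactants: 14 (3R)-3-methyl-3-RB-oxolan-2-one
Product: 16 (2R)-2-methyl-2-RB-butanedioic acid, via lithium hydroxy-carboxylate 15 (not isolated)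
Conditions: LiOH, THF/H2O, 50 °C; then NaHCO3, TEMPO (cat.), PhI(OAc)2, MeCN/H2O, rt; cold dil. HCl to pH 4
Reagents that add atoms: lithium hydroxide, [Li+].[OH-]; water, O
Why: Saponification opens the lactone, and the freed primary alcohol is oxidised in the same pot to the acid by the TEMPO oxoammonium salt; keeping the medium basic until oxidation is over prevents relactonisation, and the alkene is inert to this oxidant.

Step 10
Reactants: 16 (2R)-2-methyl-2-RB-butanedioic acid
Product: 17 dimethyl (2R)-2-methyl-2-RB-butanedioate
Conditions: MeI, K2CO3, DMF, rt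
Reagents that add atoms: iodomethane, CI
Why: O-Alkylation of both carboxylates, which is insensitive to hindrance at the C19 carboxyl.

Step 11
Reactants: 17 dimethyl (2R)-2-methyl-2-RB-butanedioate
Product: 18 (3R)-4-methoxy-3-methyl-4-oxo-3-RB-butanoic acid
Conditions: LiOH (1.2 equiv), THF/MeOH/H2O, 0 °C → rt; cold dil. HCl to pH 4
Reagents that add atoms: lithium hydroxide, [Li+].[OH-]
Why: Selective saponification; hydroxide attacks the ester on the CH2 arm (C2) far faster than the ester on quaternary C4.

Step 12
Reactants: 18 (3R)-4-methoxy-3-methyl-4-oxo-3-RB-butanoic acid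
Product: 20 methyl (2R)-5-diazo-2-methyl-4-oxo-2-RB-pentanoate, via mixed carbonic anhydride 19 (not isolated)
Conditions: i-BuOCOCl, N-methylmorpholine, THF, −15 °C; then CH2N2, Et2O, 0 °C → rt
Reagents that add atoms: diazomethane, C=[N+]=[N-]
Why: Activation of the C2 acid as a mixed anhydride under non-acidic conditions, then C-acylation of diazomethane (first stage of the Arndt–Eistert sequence) gives the α-diazoketone; the ketal and silyl ether never meet HCl.

Step 13
Reactants: 20 methyl (2R)-5-diazo-2-methyl-4-oxo-2-RB-pentanoate
Product: 21 tricyclic cyclopropyl ketone (ring A closed; C1–C10–C20 cyclopropane on the β face)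
Conditions: Cu(acac)2 (5 mol %), toluene, 110 °C, slow addition of 20 (final 0.005 M)
Reagents that add atoms: none
Why: Cu(acac)2 decomposes the diazoketone to an electrophilic copper carbenoid at C1, which adds to the electron-rich alkene C10=C20 in an asynchronous [2+1] addition that starts at the unhindered C20 terminus and finishes at C10. The closest known reaction type is the copper-catalysed intramolecular cyclopropanation of 1-diazo-6-alken-2-ones to bicyclo[4.1.0]heptan-2-ones. Ring A closes through C1–C10 in a six-membered mode that is exo to the alkene, and the three-membered ring closes through C1–C20. C10 is set by the alkene face attacked: the tether reaches C10 from C5 through C4 on the α face and the C9 arm shields the β face, so C1 should bond on the α face and C20 be pushed to the β face, cis to H5. C1 is not an independent centre, because a cyclopropane can only be cis-fused to the six-membered ring. The step needs alkene addition to win over insertion into the tertiary allylic C5–H bond and over ylide formation with the C19 ester carbonyl; copper carbenoids insert into C–H bonds far less readily than dirhodium carbenoids, and slow addition at high dilution suppresses carbene dimers. The centres at C4, C5 and C9 are not involved.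

Step 14
Reactants: 21 tricyclic cyclopropyl ketone
Product: 23 ring-opened C2 ketone (cis-decalin; C20 now the 10β-methyl), via lithium enolate 22 (not isolated)
Conditions: Li (2.5 equiv), NH3(l)/THF, −78 °C, 10 min; isoprene; NH4Cl
Reagents that add atoms: none
Why: Dissolving-metal cleavage of a conjugated cyclopropyl ketone; the external C1–C20 bond overlaps with the carbonyl π system while C1–C10 lies near its nodal plane, so C1–C20 breaks, ammonia protonates C20 and the enolate shields C2. A small excess of lithium and no alcohol are used so that the hindered C19 ester is spared.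

Step 15
Reactants: 23 ring-opened C2 ketone
Product: 24 2β-alcohol
Conditions: LiBH(s-Bu)3, THF, −78 °C; then NaOH, H2O2, 0 °C
Reagents that add atoms: none
Why: Kinetic reduction by a bulky hydride; in the labdane-like chair of ring A, C20 and the C4 methyl are both axial on the β face and flank C2, so hydride should enter from the α face and give the 2β alcohol. A one-pot over-reduction in step 14 was avoided because it would favour the equatorial alcohol of that chair, the 2α epimer.

Step 16
Reactants: 24 2β-alcohol
Product: 25 2β-acetate
Conditions: Ac2O, pyridine, DMAP (cat.), CH2Cl2, rt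
Reagents that add atoms: acetic anhydride, CC(=O)OC(C)=O
Why: Acylation of the secondary alcohol; the acetate masks the hydroxyl during iodination and zinc insertion and is removed in step 23.

Step 17
Reactants: 25 2β-acetate
Product: 26 C8 ketone
Conditions: PPTS (cat.), acetone/H2O (10:1), 55 °C
Reagents that add atoms: water, O
Why: Acid-catalysed exchange of the dioxolane, mild enough for the primary silyl ether and the acetate; with the 2β substituent in place the natural C9 configuration keeps the side chain equatorial, so there is no drive to epimerise.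

Step 18
Reactants: 26 C8 ketone
Product: 27 C8(17) methylene compound
Conditions: Zn, CH2Br2, TiCl4 (pre-formed reagent), THF/CH2Cl2, 0 °C → rt
Reagents that add atoms: dibromomethane, BrCBr
Why: Takai–Lombardo methylenation; the non-basic geminal dimetal reagent adds to the hindered ketone without enolising it toward C9 and does not attack esters.

Step 19
Reactants: 27 C8(17) methylene compound
Product: 28 C12 alcohol
Conditions: HF·pyridine, pyridine, THF, 0 °C → rt
Reagents that add atoms: none
Why: Fluoride cleaves the primary Si–O bond; the buffered reagent leaves the acetate, the ester and the exocyclic alkene alone.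

Step 20
Reactants: 28 C12 alcohol
Product: 29 C12 iodide
Conditions: I2, PPh3, imidazole, CH2Cl2, 0 °C
Reagents that add atoms: iodine, II
Why: Appel-type iodination; iodide displaces the oxyphosphonium ion of the primary alcohol by SN2.

Step 21
Reactants: 30 methyl acetoacetate
Product: 31 methyl (E)-3-(trifluoromethylsulfonyloxy)but-2-enoate
Conditions: Tf2O, 25% aq. Me4NOH, hexanes, 5 °C
Reagents that add atoms: trifluoromethanesulfonic anhydride, O=S(=O)(OS(=O)(=O)C(F)(F)F)C(F)(F)F
Why: O-Sulfonylation of the acetoacetate enolate; with the non-chelating tetramethylammonium counter-ion the enolate reacts in its extended form, which should put the triflate trans to the ester, the (E) isomer needed for the 13E alkene.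

Step 22
Reactants: 29 C12 iodide; 31 methyl (E)-3-(trifluoromethylsulfonyloxy)but-2-enoate
Product: 33 fully protected target (15- and 19-methyl esters; 2β-acetate), via alkylzinc iodide 32 (not isolated)
Conditions: Zn dust (activated with BrCH2CH2Br and Me3SiCl), DMA, 40 °C; then 31, PdCl2(dppf) (5 mol %), THF, 50 °C
Reagents that add atoms: none
Why: Zinc insertion into the primary C–I bond gives an ester-tolerant alkylzinc, and Negishi coupling with the enol triflate keeps the alkene geometry; the bidentate ligand speeds reductive elimination over β-hydride elimination.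

Step 23
Reactants: 33 fully protected target
Product: 34 19-methyl ester of the target (free C15 acid and 2β-hydroxyl)
Conditions: LiOH, THF/MeOH/H2O, rt → 40 °C; dil. HCl to pH 3
Reagents that add atoms: lithium hydroxide, [Li+].[OH-]
Why: Saponification of the unhindered conjugated ester and the acetate; the ester on quaternary C4 resists hydroxide, and the 2β hydroxyl is trans to it and cannot lactonise.

Step 24
Reactants: 34 19-methyl ester of the target
Product: 35 target, (2S,4R,5S,9S,10R)-2-hydroxylabda-8(17),13E-diene-15,19-dioic acid (cis-fused; C19 carboxyl α)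
Conditions: NaSEt, DMF, 100 °C; dil. HCl
Reagents that add atoms: none
Why: SN2 dealkylation; thiolate attacks the methyl group of the remaining ester, which does not depend on access to the hindered acyl carbon, and the side chain is already a carboxylate and not a Michael acceptor.

## Compound list

1 | 1,4-dioxaspiro[4.5]dec-6-en-8-one | O=C1C=CC2(CC1)OCCO2 | starting material
2 | 7-iodo-1,4-dioxaspiro[4.5]dec-6-en-8-one | O=C1C(I)=CC2(CC1)OCCO2 | intermediate
3 | (8R)-7-iodo-1,4-dioxaspiro[4.5]dec-6-en-8-ol | O[C@H]1C(I)=CC2(CC1)OCCO2 | intermediate
4 | (8R)-8-[(1-ethoxyethenyl)oxy]-7-iodo-1,4-dioxaspiro[4.5]dec-6-ene (ketene acetal, not isolated) | C=C(OCC)O[C@H]1C(I)=CC2(CC1)OCCO2 | intermediate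
5 | ethyl [(6S)-7-iodo-1,4-dioxaspiro[4.5]dec-7-en-6-yl]acetate | CCOC(=O)C[C@@H]1C(I)=CCCC12OCCO2 | intermediate
6 | 2-[(6S)-7-iodo-1,4-dioxaspiro[4.5]dec-7-en-6-yl]ethanol | OCC[C@@H]1C(I)=CCCC12OCCO2 | intermediate
7 | tert-butyl{2-[(6S)-7-iodo-1,4-dioxaspiro[4.5]dec-7-en-6-yl]ethoxy}dimethylsilane | CC(C)(C)[Si](C)(C)OCC[C@@H]1C(I)=CCCC12OCCO2 | intermediate
8 | [(6R)-6-[2-(TBS-oxy)ethyl]-1,4-dioxaspiro[4.5]dec-7-en-7-yl]lithium (not isolated) | CC(C)(C)[Si](C)(C)OCC[C@@H]1C([Li])=CCCC12OCCO2 | intermediate
9 | [(6R)-6-[2-(TBS-oxy)ethyl]-1,4-dioxaspiro[4.5]dec-7-en-7-yl]methanol | CC(C)(C)[Si](C)(C)OCC[C@@H]1C(CO)=CCCC12OCCO2 | intermediate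
10 | 3-methyloxolan-2-one (α-methyl-γ-butyrolactone), racemic | CC1CCOC1=O | starting material
11 | 2-ethoxy-3-methyl-4,5-dihydro-3H-furan-1-ium tetrafluoroborate, racemic (not isolated) | CCOC1=[O+]CCC1C.F[B-](F)(F)F | intermediate
12 | 2,2-diethoxy-3-methyloxolane, racemic | CCOC1(OCC)OCCC1C | intermediate
13 | tert-butyldimethyl{2-[(6R)-7-{[(3-methyl-4,5-dihydrofuran-2-yl)oxy]methyl}-1,4-dioxaspiro[4.5]dec-7-en-6-yl]ethoxy}silane (cyclic ketene acetal, not isolated) | CC1=C(OCC2=CCCC3(OCCO3)[C@@H]2CCO[Si](C)(C)C(C)(C)C)OCC1 | intermediate
14 | (3R)-3-methyl-3-RB-oxolan-2-one | C=C1[C@@H](CCO[Si](C)(C)C(C)(C)C)C2(OCCO2)CC[C@@H]1[C@]3(C)C(=O)OCC3 | intermediate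
15 | lithium (2R)-4-hydroxy-2-methyl-2-RB-butanoate (not isolated) | C=C1[C@@H](CCO[Si](C)(C)C(C)(C)C)C2(OCCO2)CC[C@@H]1[C@](C)(C(=O)[O-])CCO.[Li+] | intermediate
16 | (2R)-2-methyl-2-RB-butanedioic acid | C=C1[C@@H](CCO[Si](C)(C)C(C)(C)C)C2(OCCO2)CC[C@@H]1[C@](C)(C(=O)O)CC(=O)O | intermediate
17 | dimethyl (2R)-2-methyl-2-RB-butanedioate | C=C1[C@@H](CCO[Si](C)(C)C(C)(C)C)C2(OCCO2)CC[C@@H]1[C@](C)(C(=O)OC)CC(=O)OC | intermediate
18 | (3R)-4-methoxy-3-methyl-4-oxo-3-RB-butanoic acid | C=C1[C@@H](CCO[Si](C)(C)C(C)(C)C)C2(OCCO2)CC[C@@H]1[C@](C)(C(=O)OC)CC(=O)O | intermediate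
19 | mixed anhydride of 18 with isobutyl hydrogen carbonate (not isolated) | C=C1[C@@H](CCO[Si](C)(C)C(C)(C)C)C2(OCCO2)CC[C@@H]1[C@](C)(C(=O)OC)CC(=O)OC(=O)OCC(C)C | intermediate
20 | methyl (2R)-5-diazo-2-methyl-4-oxo-2-RB-pentanoate (ring B diazoketone with C10 exocyclic methylene) | C=C1[C@@H](CCO[Si](C)(C)C(C)(C)C)C2(OCCO2)CC[C@@H]1[C@](C)(C(=O)OC)CC(=O)C=[N+]=[N-] | intermediate
21 | tricyclic cyclopropyl ketone: cis-fused rings A and B, C1–C10–C20 cyclopropane on the β face (H5 β), C2 ketone, 4β-methyl, 4α-CO2Me, C8 ethylene ketal, 9β-CH2CH2OTBS | O1CCOC12CC[C@H]3[C@](C4)([C@H]4C(=O)C[C@@]3(C)C(=O)OC)[C@H]2CCO[Si](C)(C)C(C)(C)C | intermediate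
22 | lithium C1=C2 enolate of 23 (not isolated) | O1CCOC12CC[C@H]3[C@](C)(C=C([O-])C[C@@]3(C)C(=O)OC)[C@H]2CCO[Si](C)(C)C(C)(C)C.[Li+] | intermediate
23 | cis-decalin C2 ketone: 10β-methyl, 5β-H, 4β-methyl, 4α-CO2Me, C8 ethylene ketal, 9β-CH2CH2OTBS | O1CCOC12CC[C@H]3[C@](C)(CC(=O)C[C@@]3(C)C(=O)OC)[C@H]2CCO[Si](C)(C)C(C)(C)C | intermediate
24 | 2β-alcohol of 23 | O1CCOC12CC[C@H]3[C@](C)(C[C@H](O)C[C@@]3(C)C(=O)OC)[C@H]2CCO[Si](C)(C)C(C)(C)C | intermediate
25 | 2β-acetate of 24 | O1CCOC12CC[C@H]3[C@](C)(C[C@H](OC(C)=O)C[C@@]3(C)C(=O)OC)[C@H]2CCO[Si](C)(C)C(C)(C)C | intermediate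
26 | C8 ketone (2β-acetate, 19-methyl ester, 9β-CH2CH2OTBS) | O=C1CC[C@H]2[C@](C)(C[C@H](OC(C)=O)C[C@@]2(C)C(=O)OC)[C@H]1CCO[Si](C)(C)C(C)(C)C | intermediate
27 | C8(17) methylene compound (2β-acetate, 19-methyl ester, C12 OTBS) | C=C1CC[C@H]2[C@](C)(C[C@H](OC(C)=O)C[C@@]2(C)C(=O)OC)[C@H]1CCO[Si](C)(C)C(C)(C)C | intermediate
28 | C12 alcohol (2β-acetate, 19-methyl ester, C8 methylene) | C=C1CC[C@H]2[C@](C)(C[C@H](OC(C)=O)C[C@@]2(C)C(=O)OC)[C@H]1CCO | intermediate
29 | C12 iodide (2β-acetate, 19-methyl ester, C8 methylene) | C=C1CC[C@H]2[C@](C)(C[C@H](OC(C)=O)C[C@@]2(C)C(=O)OC)[C@H]1CCI | intermediate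
30 | methyl acetoacetate | CC(=O)CC(=O)OC | starting material
31 | methyl (E)-3-(trifluoromethylsulfonyloxy)but-2-enoate | COC(=O)/C=C(\C)OS(=O)(=O)C(F)(F)F | intermediate
32 | C12 alkylzinc iodide from 29 (not isolated) | C=C1CC[C@H]2[C@](C)(C[C@H](OC(C)=O)C[C@@]2(C)C(=O)OC)[C@H]1CC[Zn]I | intermediate
33 | dimethyl 2β-acetoxylabda-8(17),13E-diene-15,19-dioate (cis-fused series) | C=C1CC[C@H]2[C@](C)(C[C@H](OC(C)=O)C[C@@]2(C)C(=O)OC)[C@H]1CC/C(C)=C/C(=O)OC | intermediate
34 | 19-methyl ester of the target (15-acid, 2β-hydroxyl) | C=C1CC[C@H]2[C@](C)(C[C@H](O)C[C@@]2(C)C(=O)OC)[C@H]1CC/C(C)=C/C(=O)O | intermediate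
35 | (2S,4R,5S,9S,10R)-2-hydroxylabda-8(17),13E-diene-15,19-dioic acid (cis-fused; C19 carboxyl α) | C=C1CC[C@H]2[C@](C)(C[C@H](O)C[C@@]2(C)C(=O)O)[C@H]1CC/C(C)=C/C(=O)O | target

## Step count and risks

Total: 24 steps. Longest linear sequence: 22 steps (steps 1–6, 8–20 and 22–24); steps 7 and 21 are one-step side branches.

**Step 13 (key step).** The likeliest failure is loss of chemoselectivity. The alkene is flanked by two substituted carbons, so the carbenoid may insert into the tertiary allylic C5–H bond or dimerise. A second risk is attack on the β face of C10=C20 (trans fusion) if ring B reacts with the C4 arm equatorial. The fallback is an ionic ring closure that needs no carbene and makes C20 a methyl directly. It sets out from acid 18, which is homologated with 1,1'-carbonyldiimidazole and Mg(O2CCH2CO2Me)2 to the β-keto ester F1. (Ph3P)AuCl/AgOTf in toluene then adds the C1 enol across C10=C20 in the Markovnikov sense, closing the six-membered ring at C10 from the same tethered α face, to give the bicyclic β-keto ester F2. LiCl in wet DMSO at 140 °C removes the extra ester (Krapcho reaction) and the route resumes at ketone 23.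

**Step 8.** Poor diastereocontrol is the main risk. A boat-like transition state would invert C4 relative to C5, and attack syn to the C9 arm would invert C5. The ring-locked acetal allows only one geometry, so conditions cannot correct this. The fallback is an open-chain Ireland–Claisen rearrangement in which the enolisation medium selects the ketene acetal geometry. Lactone 10 is opened and etherified in one operation (KOH, 4-methoxybenzyl chloride, toluene, reflux) to 4-[(4-methoxybenzyl)oxy]-2-methylbutanoic acid F3. Alcohol 9 is esterified with it (DCC, DMAP) to the allylic ester F4. LiN(i-Pr)2 in THF or THF/HMPA, then Me3SiCl and warming, gives the rearranged acid F5 with the geometry that matches the transition-state shape actually followed. DDQ removes the benzyl ether, and the freed hydroxy acid closes to lactone 14, where the route resumes.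

**Step 15.** The facial outcome depends on which chair of ring A reacts, and the two chairs are estimated to be close in energy. If the other chair reacts (C20 and the C4 methyl equatorial, ester tucked under ring B), hydride enters from the β face and gives the 2α-alcohol F6. In that chair the 2β alcohol is the equatorial, more stable epimer. The fallback therefore replaces kinetic hydride delivery by reduction through the ketyl radical anion: SmI2 in THF/H2O should reduce 23 (esters are inert) to the more stable carbinol 24. Any F6 already formed is oxidised back to 23 with Dess–Martin periodinane and resubmitted.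

**Step 14.** The risk is loss of the C19 methyl ester to excess lithium, or over-reduction of C2 on quench. The fallback runs the electron transfer on the carboxylate salt, which cannot be reduced. It sets out from 21: LiS(n-Pr) in HMPA dealkylates the ester to the cyclopropyl keto acid F7. Lithium in ammonia then opens the cyclopropane to the keto acid F8. MeI/K2CO3 in DMF re-forms the methyl ester and returns the route at 23.

## Further compounds

F1 | step 13 | dimethyl (2R)-2-methyl-4-oxo-2-RB-hexanedioate | C=C1[C@@H](CCO[Si](C)(C)C(C)(C)C)C2(OCCO2)CC[C@@H]1[C@](C)(C(=O)OC)CC(=O)CC(=O)OC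
F2 | step 13 | 1-methoxycarbonyl derivative of ketone 23 (bicyclic β-keto ester, C1 epimers) | O1CCOC12CC[C@H]3[C@](C)(C(C(=O)OC)C(=O)C[C@@]3(C)C(=O)OC)[C@H]2CCO[Si](C)(C)C(C)(C)C
F3 | step 8 | 4-[(4-methoxybenzyl)oxy]-2-methylbutanoic acid, racemic | COc1ccc(COCCC(C)C(=O)O)cc1
F4 | step 8 | [(6R)-6-[2-(TBS-oxy)ethyl]-1,4-dioxaspiro[4.5]dec-7-en-7-yl]methyl 4-[(4-methoxybenzyl)oxy]-2-methylbutanoate | COc1ccc(COCCC(C)C(=O)OCC2=CCCC3(OCCO3)[C@@H]2CCO[Si](C)(C)C(C)(C)C)cc1
F5 | step 8 | (2R)-4-[(4-methoxybenzyl)oxy]-2-methyl-2-RB-butanoic acid | C=C1[C@@H](CCO[Si](C)(C)C(C)(C)C)C2(OCCO2)CC[C@@H]1[C@](C)(C(=O)O)CCOCc1ccc(OC)cc1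
F6 | step 15 | 2α-alcohol (C2 epimer of 24) | O1CCOC12CC[C@H]3[C@](C)(C[C@@H](O)C[C@@]3(C)C(=O)OC)[C@H]2CCO[Si](C)(C)C(C)(C)C
F7 | step 14 | C19 carboxylic acid of cyclopropyl ketone 21 | O1CCOC12CC[C@H]3[C@](C4)([C@H]4C(=O)C[C@@]3(C)C(=O)O)[C@H]2CCO[Si](C)(C)C(C)(C)C
F8 | step 14 | C19 carboxylic acid of ketone 23 | O1CCOC12CC[C@H]3[C@](C)(CC(=O)C[C@@]3(C)C(=O)O)[C@H]2CCO[Si](C)(C)C(C)(C)C
A1 | alternative 1 | cis-decalin C2 ketone with C6=C7 alkene, C1 dimethyl ketal, C8–O–C12 tetrahydrofuran and C19 silyl ether | C1CO[C@H]2C=C[C@H]3[C@](C)(C(OC)(OC)C(=O)C[C@@]3(C)CO[Si](C)(C)C(C)(C)C)[C@@H]12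
A2 | alternative 2 | cis-decalin with C8 methylene, C2 silyl ether, C19 methyl ester and C12 methyl ester | C=C1CC[C@H]2[C@](C)(C[C@H](O[Si](C)(C)C(C)(C)C)C[C@@]2(C)C(=O)OC)[C@H]1CC(=O)OC
A3 | alternative 3 | cis-decalin C2 silyl enol ether with C19 ester and C8 ketal (silyl enol ether of 23) | O1CCOC12CC[C@H]3[C@](C)(C=C(O[Si](C)(C)C(C)(C)C)C[C@@]3(C)C(=O)OC)[C@H]2CCO[Si](C)(C)C(C)(C)C
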